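**Retrosynthesis**
- Ketoemblide ⇒ Yamaguchi closure of the bridging 7-membered α,β-unsaturated lactone from a 14-membered carbocyclic hydroxy-acid. This is the last ring formed.
- The 14-membered carbocycle ⇒ macro-RCM between an α-substituted tert-butyl acrylate and a butenyl terminus, which sets the trisubstituted enoate (ring alkene g=h).
- The acyclic RCM precursor ⇒ Saucy–Marbet-type [3,3] Claisen rearrangement between the methyl ketone from (S)-linalool and a Baylis–Hillman dienyl allylic alcohol. This forms the CH2–CH2 bond next to the ketone and the ester-cis-to-diene alkene.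
- The allylic alcohol ⇒ Morita–Baylis–Hillman reaction of a β-isopropyl enal made from 3-methylbutan-2-one and tert-butyl 2-(bromomethyl)acrylate.

Assumptions: (S)-(+)-linalool is the cheap chiral starting material. The MBH alcohol is used as the racemate, because its carbinol carbon becomes an sp2 carbon in the Claisen. The minor HWE alkene isomer in step 5 is separable by chromatography.

**Step 1**
Reactants: 1 (S)-linalool, (3S)-3,7-dimethylocta-1,6-dien-3-ol
Product: 2 (3S)-3-hydroxy-3,7-dimethyloct-6-en-2-one
Conditions: PdCl2 (10 mol %), CuCl, O2 (1 atm), DMF/H2O 7:1, rt → 40 °C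
Reagents that add atoms: water, O
Why: Wacker oxidation is Markovnikov at the monosubstituted vinyl group and leaves the trisubstituted prenyl alkene untouched. Water supplies the ketone oxygen and O2 only reoxidises Cu/Pd. The quaternary carbinol is not touched, so its (S) configuration carries through.

**Step 2**
Reactants: 2
Product: 3 (4S)-4-hydroxy-4-methyl-5-oxohexanal
Conditions: O3 (1 equiv), CH2Cl2/MeOH, −78 °C; then Me2S, −78 °C → rt
Reagents that add atoms: ozone, O=[O+][O-]
Why: Criegee ozonolysis cleaves the electron-rich trisubstituted alkene selectively and loses acetone, while the ketone and tertiary alcohol are inert. No stereocenter is touched.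

**Step 3**
Reactants: 3
Product: 4 (3S)-3-hydroxy-3-methylhept-6-en-2-one
Conditions: Ph3P=CH2 (from Ph3PCH3Br, KOtBu; 2.5 equiv), THF, −78 °C → rt
Reagents that add atoms: methylenetriphenylphosphorane, C=P(c1ccccc1)(c1ccccc1)c1ccccc1
Why: Wittig methylenation of the aldehyde (present as its lactol) is faster than reaction at the hindered, alkoxide-deactivated methyl ketone. The extra ylide equivalent covers deprotonation of the OH. It installs the butenyl terminus for RCM.

**Step 4**
Reactants: 5 3-methylbutan-2-one; 6 tert-butyl 2-(bromomethyl)acrylate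
Product: 7 tert-butyl 6-methyl-2-methylidene-5-oxoheptanoate
Conditions: LDA (1.05 equiv), THF, −78 °C; then 6, −78 → 0 °C
Reagents that add atoms: tert-butyl 2-(bromomethyl)acrylate, C=C(CBr)C(=O)OC(C)(C)C
Why: The kinetic enolate forms at the CH3 group, and the symmetric allyl bromide gives the same product by SN2 or SN2′ (enolate alkylation). No stereocenter is formed.

**Step 5**
Reactants: 7; 8 triethyl phosphonoacetate
Product: 9 1-tert-butyl 7-ethyl (5E)-2-methylidene-5-(propan-2-yl)hept-5-enedioate
Conditions: 8 (1.5 equiv), NaH, THF, 0 → 60 °C
Reagents that add atoms: triethyl phosphonoacetate, CCOC(=O)CP(=O)(OCC)OCC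
Why: Horner–Wadsworth–Emmons olefination under equilibrating conditions puts the ester trans to the bulkier isopropyl group, so the new CH= is cis to the ring CH2. The minor isomer is removed by chromatography.

**Step 6**
Reactants: 9
Product: 10 tert-butyl (5E)-7-hydroxy-2-methylidene-5-(propan-2-yl)hept-5-enoate
Conditions: DIBAL-H (2.2 equiv), CH2Cl2, −78 °C
Reagents that add atoms: none
Why: DIBAL reduces the unhindered ethyl enoate to the allylic alcohol at low temperature. The α-substituted tert-butyl acrylate is too hindered and too poorly electrophilic to compete. The alkene geometry is unchanged.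

**Step 7**
Reactants: 10
Product: 11 tert-butyl (5E)-2-methylidene-7-oxo-5-(propan-2-yl)hept-5-enoate
Conditions: MnO2 (10 equiv), CH2Cl2, rt
Reagents that add atoms: none
Why: MnO2 oxidises the allylic alcohol selectively to the enal without isomerising the alkene.

**Step 8**
Reactants: 11; 12 methyl acrylate
Product: 13 tert-butyl (5E)-7-hydroxy-8-(methoxycarbonyl)-2-methylidene-5-(propan-2-yl)nona-5,8-dienoate, racemic at C7
Conditions: DABCO (30 mol %), neat methyl acrylate (5 equiv), rt, 7 d
Reagents that add atoms: methyl acrylate, C=CC(=O)OC
Why: Morita–Baylis–Hillman reaction gives the allylic alcohol. Blocking of the β-position suppresses Rauhut–Currier side reactions. The new carbinol stereocenter is racemic and is erased in step 9.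

**Step 9 (key step)**
Reactants: 4; 13
Product: 14 methyl (2Z,4E)-8-(tert-butoxycarbonyl)-2-[(4S)-4-hydroxy-4-methyl-3-oxooct-7-en-1-yl]-5-(propan-2-yl)nona-2,4,8-trienoate
Conditions: HC(OMe)3 (4 equiv), PPTS (10 mol %), BHT (cat.), toluene, 110 °C, 3 h (MeOH removed); then sealed tube 140 °C, 12 h
Reagents that add atoms: none
Why: Ketal exchange gives the allyl enol ether in situ, and the Claisen [3,3] rearrangement (Saucy–Marbet type) forms the CH2–CH2 bond at the unsubstituted acrylate terminus. Bond formation at the isopropyl-bearing alkene terminus would create a quaternary center and is disfavoured. The quaternary carbon has no α-H, so enolisation is only possible at the methyl group, which fixes the regiochemistry. The chair transition state places the dienyl group equatorial, trans to the new CH2 and cis to the ester, which is the geometry required in the target. The mild acid (PPTS) is not expected to trigger α-ketol isomerisation. The (S) carbinol lies outside the six-atom array and is retained.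

**Step 10**
Reactants: 14
Product: 15 14-membered carbocyclic diene-enoate tert-butyl ester (free (S) tertiary alcohol, ketone, ring alkene g=h with CO2tBu cis to CH2 i)
Conditions: Hoveyda–Grubbs II (10 mol %), 1,4-benzoquinone (10 mol %), toluene (2 mM), 60 °C, N2 sweep
Reagents that add atoms: none (ethylene is lost)
Why: Ring-closing metathesis joins the acrylate and butenyl termini. High dilution disfavours oligomerisation, and the 14-membered ring favours the E ring alkene, which places CO2tBu cis to the ring CH2 (i).

**Step 11**
Reactants: 15
Product: 16 the corresponding 14-membered carbocyclic carboxylic acid (hydroxy-acid)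
Conditions: TFA/CH2Cl2 1:4, 0 °C → rt
Reagents that add atoms: none
Why: Acidolysis removes the tert-butyl ester (isobutene lost) and leaves the methyl dienoate, ketone and tertiary alcohol intact.

**Step 12**
Reactants: 16
Product: 17 ketoemblide
Conditions: 2,4,6-Cl3C6H2COCl, Et3N, THF, rt; then syringe-pump addition into DMAP (6 equiv), toluene, 80 °C
Reagents that add atoms: none (the acyl chloride is only an activator)
Why: Yamaguchi lactonisation, via the mixed anhydride, closes the 7-membered unsaturated lactone, because the acid on the ring alkene is cis to the chain leading to the tertiary alcohol. The quaternary stereocenter is not involved.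

**Compound list**
1 | (S)-linalool, (3S)-3,7-dimethylocta-1,6-dien-3-ol | CC(C)=CCC[C@](C)(O)C=C | starting material
2 | (3S)-3-hydroxy-3,7-dimethyloct-6-en-2-one | CC(C)=CCC[C@](C)(O)C(C)=O | intermediate
3 | (4S)-4-hydroxy-4-methyl-5-oxohexanal | O=CCC[C@](C)(O)C(C)=O | intermediate
4 | (3S)-3-hydroxy-3-methylhept-6-en-2-one | C=CCC[C@](C)(O)C(C)=O | intermediate
5 | 3-methylbutan-2-one | CC(=O)C(C)C | starting material
6 | tert-butyl 2-(bromomethyl)acrylate | C=C(CBr)C(=O)OC(C)(C)C | starting material
7 | tert-butyl 6-methyl-2-methylidene-5-oxoheptanoate | CC(C)C(=O)CCC(=C)C(=O)OC(C)(C)C | intermediate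
8 | triethyl phosphonoacetate | CCOC(=O)CP(=O)(OCC)OCC | starting material
9 | 1-tert-butyl 7-ethyl (5E)-2-methylidene-5-(propan-2-yl)hept-5-enedioate | CCOC(=O)/C=C(/C(C)C)CCC(=C)C(=O)OC(C)(C)C | intermediate
10 | tert-butyl (5E)-7-hydroxy-2-methylidene-5-(propan-2-yl)hept-5-enoate | OC/C=C(/C(C)C)CCC(=C)C(=O)OC(C)(C)C | intermediate
11 | tert-butyl (5E)-2-methylidene-7-oxo-5-(propan-2-yl)hept-5-enoate | O=C/C=C(/C(C)C)CCC(=C)C(=O)OC(C)(C)C | intermediate
12 | methyl acrylate | C=CC(=O)OC | starting material
13 | tert-butyl (5E)-7-hydroxy-8-(methoxycarbonyl)-2-methylidene-5-(propan-2-yl)nona-5,8-dienoate (racemic at C7) | COC(=O)C(=C)C(O)/C=C(/C(C)C)CCC(=C)C(=O)OC(C)(C)C | intermediate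
14 | seco-precursor, methyl (2Z,4E)-8-(tert-butoxycarbonyl)-2-[(4S)-4-hydroxy-4-methyl-3-oxooct-7-en-1-yl]-5-(propan-2-yl)nona-2,4,8-trienoate | C=CCC[C@](C)(O)C(=O)CC/C(C(=O)OC)=C/C=C(/C(C)C)CCC(=C)C(=O)OC(C)(C)C | intermediate
15 | 14-membered carbocycle, tert-butyl ester | COC(=O)/C1=C\C=C(\C(C)C)CC/C(C(=O)OC(C)(C)C)=C/CC[C@](C)(O)C(=O)CC1 | intermediate
16 | 14-membered carbocyclic hydroxy-acid | COC(=O)/C1=C\C=C(\C(C)C)CC/C(C(=O)O)=C/CC[C@](C)(O)C(=O)CC1 | intermediate
17 | ketoemblide | COC(=O)/C1=C\C=C(\C(C)C)CCC2=CCC[C@](C)(OC2=O)C(=O)CC1 | target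

**Totals:** 12 steps in total. The longest linear sequence is 9 steps (3-methylbutan-2-one 5 → 7 → 9 → 10 → 11 → 13 → 14 → 15 → 16 → 17). The linalool branch (1 → 2 → 3 → 4) is 3 steps and joins at step 9.

**Three steps most likely to fail**
1. **Step 9, Claisen coupling.** The dienyl allylic alcohol may ionise under acid or heat, and the hindered α-quaternary ketone may ketalise slowly.
2. **Step 10, macro-RCM.** The 1,1-disubstituted acrylate and dienoate are poor metathesis partners, and oligomerisation competes. *Fallback:* swap the acrylate terminus for a bis(trifluoroethyl)phosphonoacetate, ozonolyse the butenyl terminus to the aldehyde, and close the ring by an intramolecular Still–Gennari olefination.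
3. **Step 8, MBH on the β,β-disubstituted enal.** The enal is a poor electrophile and the reaction is slow. *Fallback:* make 13 by Nozaki–Hiyama–Kishi-type 1,2-addition of methyl 2-bromoacrylate (CrCl2/NiCl2, DMF) to enal 11.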